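**Retrosynthetic overview**

1. Locants (ad hoc, used throughout): C1 = quaternary C(CH3)(C12H2–O); cyclobutane = C2 (H, on C1), C3 (H, on C4), C8 (CH3, on C9), C7 (H, on C6); C4 = CH(CH3); C5 = CH2; C6 = C=O; C9 = CH2; C10, C11 = CH–O (C11 on C1). Target 35 ⇐ three angelates put on last, one per step (O12, then O10, then O11) ⇐ triol 31 ⇐ tribenzyl ether 30 ⇐ one-carbon ring enlargement (C5 inserted between C6 and C4) of the bicyclo[2.1.1]hexan-2-one 27.
2. Enabling feature: both diagonals of the cyclobutane C2–C3–C8–C7 are bridged (C3/C7 by C4–C5–C6, C2/C8 by C1–C11–C10–C9), and C7–C8(CH3) next to the C6 carbonyl is a latent β-methyl enone. The four-membered ring is therefore the crossed [2+2] adduct of that enone and a C2=C3 olefin; with C5 left out the two olefins are 1,5-related, the arrangement that adds crossed (rule of five).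
3. Key disconnection: C3–C8 and C2–C7 of 27 ⇐ transannular crossed [2+2] photocycloaddition of the (2E,8E)-cyclodeca-2,8-dienone 25; the C4 methyl group steers the facial sense.
4. 25 ⇐ Nozaki–Hiyama–Kishi closure of C6–C7 in 22. C10 comes from a chelation-controlled propargylation, the C7=C8 vinyl iodide from carboalumination–iodination, C1/C11 and the E C2=C3 olefin from a glycolate Ireland–Claisen rearrangement, and C3/C4 from an Evans syn-aldol reaction of enal 4.
5. Ring order: ten-membered carbocycle (step 15) → cyclobutane, both five-membered rings and the seven-membered rings in one operation (step 17) → cyclopentanone enlarged to the cyclohexanone (step 18).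

Key step: step 17

Remark: compounds 1, 2, 5, 10 and 32 and the reagents on the Conditions lines are taken as commercial; CIP descriptors follow the numbering of each name, and the SMILES in the list are decisive.

**Route**

Step 1
Reactants: 1 1-(benzyloxy)propan-2-one; 2 diethyl {2-[methoxy(methyl)amino]-2-oxoethyl}phosphonate
Product: 3 (E)-4-(benzyloxy)-N-methoxy-N,3-dimethylbut-2-enamide
Conditions: NaH, THF, 0 °C → rt; chromatographic removal of the (Z)-isomer
Reagents that add atoms: none
Why: Horner–Wadsworth–Emmons olefination of the α-alkoxy methyl ketone should give mainly the (E)-enamide (amide trans to CH2OBn).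

Step 2
Reactants: 3 (E)-4-(benzyloxy)-N-methoxy-N,3-dimethylbut-2-enamide
Product: 4 (E)-4-(benzyloxy)-3-methylbut-2-enal
Conditions: iBu2AlH, THF, −78 °C; aq. potassium sodium tartrate work-up
Reagents that add atoms: none
Why: Weinreb amide reduction stops at the aldehyde because the chelated tetrahedral intermediate survives until work-up, and the olefin geometry is untouched.

Step 3
Reactants: 4 (E)-4-(benzyloxy)-3-methylbut-2-enal; 5 (S)-4-benzyl-3-propanoyloxazolidin-2-one
Product: 7 (S)-4-benzyl-3-[(2S,3R,4E)-6-(benzyloxy)-3-hydroxy-2,5-dimethylhex-4-enoyl]oxazolidin-2-one, via dibutylboron enolate 6 (not isolated)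
Conditions: Bu2BOTf, iPr2NEt, CH2Cl2, −78 → 0 °C; then 4, −78 → 0 °C; pH 7 buffer, MeOH, H2O2
Reagents that add atoms: none
Why: Evans syn-aldol reaction in which the (Z)-boron enolate adds through a Zimmerman–Traxler chair on the face dictated by the (S)-benzyl auxiliary, setting C3 and C4 syn (C4 keeps this spatial arrangement to the end, only its descriptor changes).

Step 4
Reactants: 7 the aldol adduct
Product: 8 (2R,3R,4E)-6-(benzyloxy)-2,5-dimethylhex-4-ene-1,3-diol
Conditions: LiBH4, Et2O/MeOH, 0 °C
Reagents that add atoms: none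
Why: reductive cleavage of the N-acyloxazolidinone releases the primary alcohol and the recoverable auxiliary without touching the stereocentres.

Step 5
Reactants: 8 the diol
Product: 9 (2E,4R,5R)-1-(benzyloxy)-6-(tert-butyldimethylsilyloxy)-2,5-dimethylhex-2-en-4-ol
Conditions: tert-butyldimethylsilyl chloride, imidazole, CH2Cl2, −20 → 0 °C
Reagents that add atoms: tert-butyldimethylsilyl chloride, CC(C)(C)[Si](C)(C)Cl
Why: selective monosilylation, the primary hydroxyl of the 1,3-diol reacting far faster than the secondary allylic one.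

Step 6
Reactants: 9 the monosilyl ether; 10 (benzyloxy)acetyl chloride
Product: 11 (2E,4R,5R)-1-(benzyloxy)-6-(tert-butyldimethylsilyloxy)-2,5-dimethylhex-2-en-4-yl (benzyloxy)acetate
Conditions: pyridine, DMAP (cat.), CH2Cl2, 0 °C → rt
Reagents that add atoms: none
Why: DMAP-catalysed acylation of the secondary allylic alcohol installs the glycolate needed for the sigmatropic step.

Step 7
Reactants: 11 the allylic glycolate
Product: 14 (2S,3S,4E,6S)-2-(benzyloxy)-3-[(benzyloxy)methyl]-7-(tert-butyldimethylsilyloxy)-3,6-dimethylhept-4-enoic acid, via silyl ketene acetal 12 (not isolated), via trimethylsilyl ester 13 (not isolated)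
Conditions: LiN(SiMe3)2, Me3SiCl, THF, −78 °C → rt; dilute HCl work-up
Reagents that add atoms: none
Why: glycolate Ireland–Claisen rearrangement in which the chelated (Z)-enolate is silylated and rearranges through a chair with the C3 substituent equatorial, so that chirality passes from C3 to the new quaternary C1 and to C11 (O11 syn to C12) and the C2=C3 olefin forms E.

Step 8
Reactants: 14 the acid
Product: 15 (2S,3S,4E,6S)-2-(benzyloxy)-3-[(benzyloxy)methyl]-7-(tert-butyldimethylsilyloxy)-3,6-dimethylhept-4-en-1-ol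
Conditions: LiAlH4, THF, 0 °C → rt
Reagents that add atoms: none
Why: hydride reduction of the carboxylic acid to the primary alcohol, to which silyl and benzyl ethers are inert.

Step 9
Reactants: 15 the primary alcohol
Product: 16 (2S,3S,4E,6S)-2-(benzyloxy)-3-[(benzyloxy)methyl]-7-(tert-butyldimethylsilyloxy)-3,6-dimethylhept-4-enal
Conditions: Dess–Martin periodinane, CH2Cl2, 0 °C → rt
Reagents that add atoms: none
Why: Dess–Martin oxidation gives the α-benzyloxy aldehyde under mild conditions that should not epimerise C11.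

Step 10
Reactants: 16 the α-benzyloxy aldehyde
Product: 17 (4S,5S,6S,7E,9S)-5-(benzyloxy)-6-[(benzyloxy)methyl]-10-(tert-butyldimethylsilyloxy)-6,9-dimethyldec-7-en-1-yn-4-ol
Conditions: allenyltributylstannane, MgBr2·OEt2, CH2Cl2, −78 → −20 °C
Reagents that add atoms: allenyltributylstannane, C=C=C[Sn](CCCC)(CCCC)CCCC
Why: chelation-controlled (Cram chelate) SE2' propargylation in which MgBr2 bridges the aldehyde and the C11 benzyloxy oxygen and the stannane attacks anti to the quaternary C1, giving the syn (10S,11S) homopropargylic alcohol.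

Step 11
Reactants: 17 the homopropargylic alcohol
Product: 18 (4S,5S,6S,7E,9S)-4,5-bis(benzyloxy)-6-[(benzyloxy)methyl]-10-(tert-butyldimethylsilyloxy)-6,9-dimethyldec-7-en-1-yne
Conditions: NaH, benzyl bromide, Bu4NI (cat.), THF/DMF, 0 °C → rt
Reagents that add atoms: benzyl bromide, BrCc1ccccc1
Why: Williamson benzylation protects the C10 hydroxyl so that all three oxygens are freed later in one hydrogenolysis.

Step 12
Reactants: 18 the terminal alkyne
Product: 20 (1E,4S,5S,6S,7E,9S)-4,5-bis(benzyloxy)-6-[(benzyloxy)methyl]-10-(tert-butyldimethylsilyloxy)-1-iodo-2,6,9-trimethyldeca-1,7-diene, via alkenylalane 19 (not isolated)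
Conditions: AlMe3, Cp2ZrCl2, H2O (cat.), CH2Cl2, −20 → 0 °C; then I2, THF, −30 °C
Reagents that add atoms: trimethylaluminium, C[Al](C)C; iodine, II
Why: Negishi carboalumination adds CH3 and Al syn across the alkyne with CH3 on the internal carbon, and iodinolysis with retention gives the (E)-vinyl iodide (C7=C8).

Step 13
Reactants: 20 the silyl ether
Product: 21 (2S,3E,5S,6S,7S,9E)-6,7-bis(benzyloxy)-5-[(benzyloxy)methyl]-10-iodo-2,5,9-trimethyldeca-3,9-dien-1-ol
Conditions: HF·pyridine, pyridine/THF, 0 °C → rt
Reagents that add atoms: none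
Why: fluoride cleaves the primary silyl ether while benzyl ethers and the vinyl iodide are stable.

Step 14
Reactants: 21 the primary alcohol
Product: 22 (2S,3E,5S,6S,7S,9E)-6,7-bis(benzyloxy)-5-[(benzyloxy)methyl]-10-iodo-2,5,9-trimethyldeca-3,9-dienal
Conditions: Dess–Martin periodinane, NaHCO3, CH2Cl2, 0 °C; used at once
Reagents that add atoms: none
Why: buffered Dess–Martin oxidation gives the α-branched β,γ-unsaturated aldehyde without acid or base that could epimerise C4 or move the olefin into conjugation.

Step 15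
Reactants: 22 the iodo aldehyde
Product: 24 (2E,5S,6S,7S,8E,10S)-5,6-bis(benzyloxy)-7-[(benzyloxy)methyl]-3,7,10-trimethylcyclodeca-2,8-dien-1-ol (carbinol epimers), via alkenylchromium species 23 (not isolated)
Conditions: CrCl2 (excess), NiCl2 (cat.), DMSO, rt, slow addition, 0.002 M
Reagents that add atoms: none
Why: intramolecular Nozaki–Hiyama–Kishi reaction in which the alkenylchromium species adds to the aldehyde with retention of olefin geometry and tolerance of the epimerisable C4 centre; the new carbinol centre C6 is removed in step 16.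

Step 16
Reactants: 24 the macrocyclic allylic alcohol
Product: 25 (2E,5S,6S,7S,8E,10S)-5,6-bis(benzyloxy)-7-[(benzyloxy)methyl]-3,7,10-trimethylcyclodeca-2,8-dien-1-one
Conditions: Dess–Martin periodinane, CH2Cl2, 0 °C → rt
Reagents that add atoms: none
Why: Dess–Martin oxidation of the allylic alcohol gives the dienone in which the C7=C8 enone and the C2=C3 olefin are 1,5-related through C6 and C4.

Step 17
Reactants: 25 the (2E,8E)-cyclodecadienone
Product: 27 tri-O-benzyl tricyclic nor-ketone (bicyclo[2.1.1]hexan-2-one core; C4-CH3 syn to C2-H), via triplet 1,4-biradical 26 (not isolated)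
Conditions: hν (350 nm lamps, Pyrex), degassed MeCN, 0.005 M, rt
Reagents that add atoms: none
Why: Excitation of the β-methyl enone and intersystem crossing give the triplet enone, whose β-carbon C8 bonds to C3 to give a triplet 1,4-biradical (C7/C2) that closes after spin inversion; this is the crossed intramolecular enone–olefin [2+2] photocycloaddition of 1,5-hexadien-3-ones to bicyclo[2.1.1]hexan-2-ones, here in the transannular form known for (E,E)-cyclodeca-1,5-diene (germacrane-type) rings. The first bond closes the cyclopentanone C3–C4–C6–C7–C8 (five-membered, rule of five), radical recombination C7–C2 closes the cyclobutane and with it the second five-membered ring, and the same two bonds turn the ten-membered ring into the seven-membered rings through C1–C11–C10–C9 by transannular closure. The step needs crossed rather than straight regiochemistry, and the two-atom C4–C6 link between C3 and C7 secures it: either possible first bond (C8–C3 or C7–C2) makes a five-membered ring and both lead to the crossed adduct, whereas the straight adduct would be a bicyclo[2.2.0]hexanone. The relative configuration of C2, C3, C7 and C8 is fixed by the ring, because the chain C9–C10–C11–C1 can only span C8 and C2 on the face opposite the C4–C6 bridge, so C8-CH3 and C2-H end up syn to that bridge whatever happens to the olefin geometries in the biradical. The sense of the cage relative to C1, C10 and C11 is controlled by C4, whose methyl group takes the outside position anti to the forming C3–C8 bond and so ends up syn to C2-H and away from C8-CH3 as in the target, while mismatched biradicals should revert to 25. Light of 350 nm does not excite the benzyl ethers, and the angelates, which could isomerise under irradiation, are not yet present.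

Step 18
Reactants: 27 the bicyclo[2.1.1]hexan-2-one
Product: 30 tri-O-benzyl ether of triol 31 (cyclohexanone; C5 inserted), via dibromomethyl lithium alkoxide 28 (not isolated), via lithium enolate 29 (not isolated)
Conditions: CH2Br2, lithium 2,2,6,6-tetramethylpiperidide, THF, −78 °C; then n-BuLi, −78 → 0 °C; then H2O
Reagents that add atoms: dibromomethane, BrCBr
Why: β-oxido carbenoid ring enlargement (Taguchi–Nozaki–Yamamoto) in which LiCHBr2 adds to the strained ketone, Br/Li exchange gives the carbenoid, and the better migrating group, the normal secondary C4 rather than the high-s-character bridgehead C7, should shift with retention to give the enolate that is protonated to the cyclohexanone with C4-CH3 unchanged.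

Step 19
Reactants: 30 the tribenzyl ether
Product: 31 core triol (target without its three acyl groups)
Conditions: H2 (1 atm), Pd(OH)2/C, EtOAc/MeOH, rt
Reagents that add atoms: none
Why: hydrogenolysis removes the three benzyl ethers; no olefin is left, and the ketone and the cyclobutane are inert under these conditions.

Step 20
Reactants: 31 the triol; 32 angelic acid [(Z)-2-methylbut-2-enoic acid]
Product: 33 12-O-angeloyl diol (C10-OH and C11-OH free)
Conditions: 32 (1.05 equiv), 2,4,6-trichlorobenzoyl chloride, Et3N, toluene, rt; then 31, toluene, 45 °C (no DMAP)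
Reagents that add atoms: none
Why: Yamaguchi-type esterification through the mixed 2,4,6-trichlorobenzoic anhydride, run without the nucleophilic base that isomerises angelates to tiglates, should deliver the single equivalent of acyl donor to the primary C12 hydroxyl, the most accessible of the three, and any partial ester formed elsewhere still converges on 35 because every hydroxyl is acylated by the end of step 22.

Step 21
Reactants: 33 the 12-O-angelate; 32 angelic acid
Product: 34 10,12-di-O-angeloyl alcohol (C11-OH free)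
Conditions: 32 (1.2 equiv), 2,4,6-trichlorobenzoyl chloride, Et3N, toluene, rt; then 33, toluene, 65 °C (no DMAP)
Reagents that add atoms: none
Why: the same mixed-anhydride esterification at higher temperature should acylate the C10 hydroxyl, which is flanked by the C9 methylene, in preference to the C11 hydroxyl next to the quaternary C1, and an acyl shift between O10 and O11 would be harmless since step 22 esterifies whichever hydroxyl remains.

Step 22
Reactants: 34 the 10,12-di-O-angelate; 32 angelic acid
Product: 35 the target triangelate CNP0214984.1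
Conditions: 32 (3 equiv), 2,4,6-trichlorobenzoyl chloride, Et3N, toluene, rt; then 34, toluene, 80 °C (no DMAP)
Reagents that add atoms: none
Why: an excess of the mixed anhydride at 80 °C should force acylation of the last, neopentyl-type C11 hydroxyl, the medium staying free of nucleophilic catalysts so that all three angelates keep their Z geometry.

**Compound list**

1 | 1-(benzyloxy)propan-2-one | CC(=O)COCc1ccccc1 | starting material
2 | diethyl {2-[methoxy(methyl)amino]-2-oxoethyl}phosphonate | CCOP(=O)(CC(=O)N(C)OC)OCC | starting material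
3 | (E)-4-(benzyloxy)-N-methoxy-N,3-dimethylbut-2-enamide | CON(C)C(=O)/C=C(\C)COCc1ccccc1 | intermediate
4 | (E)-4-(benzyloxy)-3-methylbut-2-enal | O=C/C=C(\C)COCc1ccccc1 | intermediate
5 | (S)-4-benzyl-3-propanoyloxazolidin-2-one | CCC(=O)N1[C@@H](Cc2ccccc2)COC1=O | starting material
6 | dibutylboron (Z)-enolate of 5 | C/C=C(\OB(CCCC)CCCC)N1[C@@H](Cc2ccccc2)COC1=O | intermediate (not isolated)
7 | Evans syn-aldol adduct (2S,3R) | c1ccccc1COC/C(C)=C/[C@@H](O)[C@H](C)C(=O)N2[C@@H](Cc3ccccc3)COC2=O | intermediate
8 | (2R,3R,4E)-6-(benzyloxy)-2,5-dimethylhex-4-ene-1,3-diol | c1ccccc1COC/C(C)=C/[C@@H](O)[C@H](C)CO | intermediate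
9 | (2E,4R,5R)-1-(benzyloxy)-6-(tert-butyldimethylsilyloxy)-2,5-dimethylhex-2-en-4-ol | c1ccccc1COC/C(C)=C/[C@@H](O)[C@H](C)CO[Si](C)(C)C(C)(C)C | intermediate
10 | (benzyloxy)acetyl chloride | O=C(Cl)COCc1ccccc1 | starting material
11 | allylic (benzyloxy)acetate of 9 | c1ccccc1COC/C(C)=C/[C@@H](OC(=O)COCc2ccccc2)[C@H](C)CO[Si](C)(C)C(C)(C)C | intermediate
12 | (Z)-trimethylsilyl ketene acetal of 11 | c1ccccc1COC/C(C)=C/[C@@H](O/C(=C/OCc2ccccc2)O[Si](C)(C)C)[C@H](C)CO[Si](C)(C)C(C)(C)C | intermediate (not isolated)
13 | trimethylsilyl ester of 14 | c1ccccc1COC[C@](C)(/C=C/[C@H](C)CO[Si](C)(C)C(C)(C)C)[C@H](OCc2ccccc2)C(=O)O[Si](C)(C)C | intermediate (not isolated)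
14 | (2S,3S,4E,6S)-2-(benzyloxy)-3-[(benzyloxy)methyl]-7-(tert-butyldimethylsilyloxy)-3,6-dimethylhept-4-enoic acid | c1ccccc1COC[C@](C)(/C=C/[C@H](C)CO[Si](C)(C)C(C)(C)C)[C@H](OCc2ccccc2)C(=O)O | intermediate
15 | corresponding hept-4-en-1-ol | c1ccccc1COC[C@](C)(/C=C/[C@H](C)CO[Si](C)(C)C(C)(C)C)[C@H](OCc2ccccc2)CO | intermediate
16 | corresponding hept-4-enal | c1ccccc1COC[C@](C)(/C=C/[C@H](C)CO[Si](C)(C)C(C)(C)C)[C@H](OCc2ccccc2)C=O | intermediate
17 | (4S,5S,6S,7E,9S)-homopropargylic alcohol | c1ccccc1COC[C@](C)(/C=C/[C@H](C)CO[Si](C)(C)C(C)(C)C)[C@H](OCc2ccccc2)[C@@H](O)CC#C | intermediate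
18 | tribenzyl ether alkyne | c1ccccc1COC[C@](C)(/C=C/[C@H](C)CO[Si](C)(C)C(C)(C)C)[C@H](OCc2ccccc2)[C@@H](OCc3ccccc3)CC#C | intermediate
19 | (E)-alkenyl(dimethyl)alane from 18 | c1ccccc1COC[C@](C)(/C=C/[C@H](C)CO[Si](C)(C)C(C)(C)C)[C@H](OCc2ccccc2)[C@@H](OCc3ccccc3)C/C(C)=C/[Al](C)C | intermediate (not isolated)
20 | (E)-vinyl iodide silyl ether | c1ccccc1COC[C@](C)(/C=C/[C@H](C)CO[Si](C)(C)C(C)(C)C)[C@H](OCc2ccccc2)[C@@H](OCc3ccccc3)C/C(C)=C/I | intermediate
21 | (2S,3E,5S,6S,7S,9E)-iodo dienol | c1ccccc1COC[C@](C)(/C=C/[C@H](C)CO)[C@H](OCc2ccccc2)[C@@H](OCc3ccccc3)C/C(C)=C/I | intermediate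
22 | (2S,3E,5S,6S,7S,9E)-iodo dienal | c1ccccc1COC[C@](C)(/C=C/[C@H](C)C=O)[C@H](OCc2ccccc2)[C@@H](OCc3ccccc3)C/C(C)=C/I | intermediate
23 | alkenylchromium dichloride from 22 | c1ccccc1COC[C@](C)(/C=C/[C@H](C)C=O)[C@H](OCc2ccccc2)[C@@H](OCc3ccccc3)C/C(C)=C/[Cr](Cl)Cl | intermediate (not isolated)
24 | (2E,8E)-cyclodeca-2,8-dien-1-ol (C6 carbinol epimers) | c1ccccc1COC[C@]1(C)/C=C/[C@H](C)C(O)/C=C(C)/C[C@H](OCc2ccccc2)[C@H]1OCc3ccccc3 | intermediate
25 | (2E,5S,6S,7S,8E,10S)-5,6-bis(benzyloxy)-7-[(benzyloxy)methyl]-3,7,10-trimethylcyclodeca-2,8-dien-1-one | c1ccccc1COC[C@]1(C)/C=C/[C@H](C)C(=O)/C=C(C)/C[C@H](OCc2ccccc2)[C@H]1OCc3ccccc3 | intermediate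
26 | triplet 1,4-biradical (C8–C3 bonded; radicals at C7 and C2) | c1ccccc1COC[C@]1(C)[CH][C@@H]2[C@H](C)C(=O)[CH][C@]2(C)C[C@H](OCc3ccccc3)[C@H]1OCc4ccccc4 | intermediate (not isolated)
27 | tricyclic nor-ketone: 3-methylbicyclo[2.1.1]hexan-2-one whose one-carbon bridges C2 and C8 are joined by C1–C11–C10–C9; tri-O-benzyl; C4-CH3 syn to C2-H | c1ccccc1COC[C@]1(C)[C@H]2[C@@H]3[C@H](C)C(=O)[C@H]2[C@]3(C)C[C@H](OCc4ccccc4)[C@H]1OCc5ccccc5 | intermediate
28 | lithium alkoxide of the C6 dibromomethyl carbinol (C6 configuration open) | c1ccccc1COC[C@]1(C)[C@H]2[C@@H]3[C@H](C)C([O-])(C(Br)Br)[C@H]2[C@]3(C)C[C@H](OCc4ccccc4)[C@H]1OCc5ccccc5.[Li+] | intermediate (not isolated)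
29 | lithium enolate (C5=C6) of 30 | c1ccccc1COC[C@]1(C)[C@H]2[C@@H]3[C@H](C)C=C([O-])[C@H]2[C@]3(C)C[C@H](OCc4ccccc4)[C@H]1OCc5ccccc5.[Li+] | intermediate (not isolated)
30 | tri-O-benzyl ether of triol 31 | c1ccccc1COC[C@]1(C)[C@H]2[C@@H]3[C@H](C)CC(=O)[C@H]2[C@]3(C)C[C@H](OCc4ccccc4)[C@H]1OCc5ccccc5 | intermediate
31 | core triol (C10-OH, C11-OH, C12-OH; ketone at C6) | OC[C@]1(C)[C@H]2[C@@H]3[C@H](C)CC(=O)[C@H]2[C@]3(C)C[C@H](O)[C@H]1O | intermediate
32 | angelic acid | C/C=C(/C)C(=O)O | starting material
33 | 12-O-angeloyl diol (C10-OH and C11-OH free) | C/C=C(/C)C(=O)OC[C@]1(C)[C@H]2[C@@H]3[C@H](C)CC(=O)[C@H]2[C@]3(C)C[C@H](O)[C@H]1O | intermediate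
34 | 10,12-di-O-angeloyl alcohol (C11-OH free) | C/C=C(/C)C(=O)OC[C@]1(C)[C@H]2[C@@H]3[C@H](C)CC(=O)[C@H]2[C@]3(C)C[C@H](OC(=O)/C(C)=C\C)[C@H]1O | intermediate
35 | CNP0214984.1 (triangelate) | C/C=C(/C)C(=O)OC[C@]1(C)[C@H]2[C@@H]3[C@H](C)CC(=O)[C@H]2[C@]3(C)C[C@H](OC(=O)/C(C)=C\C)[C@H]1OC(=O)/C(C)=C\C | target

**Step count and risks**

Total step count: 22. Longest linear sequence: 22 steps (1 → 35); 2, 5, 10 and 32 enter as purchased reagents.

The three steps most likely to fail:

Step 18. The 1,2-shift may proceed with migration of the bridgehead C7 instead of C4, or the amide base may simply enolise the ketone so that no carbenoid adduct forms. The fallback sets out from 27 and uses enolisation on purpose, since it can only go toward C4. Me3SiOTf/Et3N should give the silyl enol ether F1, and Et2Zn/CH2I2 the siloxycyclopropane F2. FeCl3 in DMF should open the internal cyclopropane bond to the ring-enlarged β-chloro ketone F3, and NaOAc in MeOH should eliminate it to the 4-methyl enone F4 (Ito–Saegusa ring enlargement). Li in NH3/THF at −78 °C with NH4Cl quench should then reduce the enone and remove the three benzyl groups in the same operation; protonation of the β-carbanion is expected to place the C4 methyl anti to C8-CH3. The fallback comes back to the route at triol 31.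

Step 15. Intermolecular coupling (oligomerisation) may outrun closure of the strained ten-membered ring, and the α-branched β,γ-unsaturated aldehyde may lose its C4 configuration while it waits. The fallback sets out from 21 and closes the same C6–C7 bond by a palladium-catalysed acylation. Me3SnSnMe3 with Pd(PPh3)4 should give the trimethylstannyl alcohol F5, buffered TEMPO/NaOCl/NaClO2 the stannyl carboxylic acid F6, and 1-chloro-N,N,2-trimethylprop-1-en-1-amine under neutral conditions the acid chloride F7. Intramolecular Stille acylation (Pd2(dba)3, tri(2-furyl)phosphine, toluene, high dilution) should then give the dienone directly, so the fallback comes back at 25.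

Step 22. Acylation may stall at the hindered C11 hydroxyl next to the quaternary C1, and the forcing conditions may isomerise angelate to tiglate. The fallback sets out from 34 and builds the third Z olefin in place. Coupling with 2-[bis(2,2,2-trifluoroethoxy)phosphoryl]propanoic acid (N,N'-dicyclohexylcarbodiimide, CH2Cl2, rt), which acylates hindered alcohols readily, should give the 11-O-phosphonopropanoate F8 as a mixture of epimers at the phosphonate carbon. Still–Gennari olefination (KN(SiMe3)2, 18-crown-6, THF, −78 °C, acetaldehyde) should then form the (Z)-2-methylbut-2-enoate at O11, coming back at 35.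

**Further compounds**

F1 | step 18 | silyl enol ether of 27 (C4=C6) | c1ccccc1COC[C@]1(C)[C@H]2[C@@H]3C(C)=C(O[Si](C)(C)C)[C@H]2[C@]3(C)C[C@H](OCc4ccccc4)[C@H]1OCc5ccccc5
F2 | step 18 | siloxycyclopropane (C5 added syn to C2-H) | c1ccccc1COC[C@]1(C)[C@H]2[C@@H]3[C@]4(C)C[C@]4(O[Si](C)(C)C)[C@H]2[C@]3(C)C[C@H](OCc5ccccc5)[C@H]1OCc6ccccc6
F3 | step 18 | ring-enlarged β-chloro ketone (C4 configuration open) | c1ccccc1COC[C@]1(C)[C@H]2[C@@H]3C(C)(Cl)CC(=O)[C@H]2[C@]3(C)C[C@H](OCc4ccccc4)[C@H]1OCc5ccccc5
F4 | step 18 | 4-methyl enone (C4=C5) tribenzyl ether | c1ccccc1COC[C@]1(C)[C@H]2[C@@H]3C(C)=CC(=O)[C@H]2[C@]3(C)C[C@H](OCc4ccccc4)[C@H]1OCc5ccccc5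
F5 | step 15 | trimethylstannyl alcohol | c1ccccc1COC[C@](C)(/C=C/[C@H](C)CO)[C@H](OCc2ccccc2)[C@@H](OCc3ccccc3)C/C(C)=C/[Sn](C)(C)C
F6 | step 15 | stannyl carboxylic acid | c1ccccc1COC[C@](C)(/C=C/[C@H](C)C(=O)O)[C@H](OCc2ccccc2)[C@@H](OCc3ccccc3)C/C(C)=C/[Sn](C)(C)C
F7 | step 15 | stannyl acid chloride | c1ccccc1COC[C@](C)(/C=C/[C@H](C)C(=O)Cl)[C@H](OCc2ccccc2)[C@@H](OCc3ccccc3)C/C(C)=C/[Sn](C)(C)C
F8 | step 22 | 11-O-{2-[bis(2,2,2-trifluoroethoxy)phosphoryl]propanoyl} 10,12-di-O-angelate | C/C=C(/C)C(=O)OC[C@]1(C)[C@H]2[C@@H]3[C@H](C)CC(=O)[C@H]2[C@]3(C)C[C@H](OC(=O)/C(C)=C\C)[C@H]1OC(=O)C(C)P(=O)(OCC(F)(F)F)OCC(F)(F)F
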